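Locants: C1 = CO2H, C2 = CH2, ring carbons C3–C4–C5 with O2 on C3 and O1 on C5, chain C6–C15 with the methyl on C7 and phenyl on C15.
Retrosynthesis: the C1 acid is read as a vinyl group on C3; C10=C11 is cut into a C10 aldehyde and a C11–C15 tetrazolyl sulfone; both ring C–O bonds (O1–C5, O2–C3) are cut, leaving a C3–C5 bond.
Enabling feature: in the 1,2-dioxolane, C3–C4–C5 is a three-carbon unit whose ends C3 and C5 are both fully substituted and each bound to one oxygen of the O1–O2 bridge, i.e. a cyclopropane C3–C4–C5 with O2 inserted into its C3–C5 bond.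
Forward: (R)-citronellal → C5–C10 silyloxy 1,1-disubstituted alkene → cyclopropane (C3 delivered as a rhodium carbenoid) → vinylcyclopropane → dioxolane (the only ring of the target, step 11) → C10=C11 olefination → vinyl to CH2CO2H.
Stereochemistry: C7 comes from (R)-citronellal; C3 and C5 both arise in step 11 (cis bias from the 5-exo closure, no facial bias, so diastereomers are separated); E-C14=C15 comes from a Johnson–Claisen rearrangement and E-C10=C11 from the Julia–Kocienski olefination.

Key step: step 11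

Remark: the ring carbons of 10–13 form unselectively and are carried as stereoisomer mixtures, which is harmless because step 11 breaks the C3–C5 bond and re-forms both centres; it is assumed that the four diastereomers of 14 (all diastereomeric because C7 is fixed) can be separated by chromatography.

Step 1
Reactants: 1 (R)-citronellal, (3R)-3,7-dimethyloct-6-enal
Product: 2 (4R)-4,8-dimethylnon-7-en-2-ol (mixture of C2 epimers)
Conditions: MeMgBr, Et2O, 0 °C; aq NH4Cl work-up
Reagents that add atoms: methylmagnesium bromide, C[Mg]Br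
Why: Grignard addition to the aldehyde gives the secondary alcohol, whose new carbinol centre is removed again by oxidation in step 4, while the methyl-bearing centre (future C7) is β to the carbonyl and cannot epimerise.

Step 2
Reactants: 2 (4R)-4,8-dimethylnon-7-en-2-ol
Product: 4 (4R)-4-methylheptane-1,6-diol (C6 epimers), via ozonide 3 (not isolated)
Conditions: O3, CH2Cl2, −78 °C; then NaBH4, MeOH, −78 °C → rt
Reagents that add atoms: ozone, [O-][O+]=O
Why: Ozonolysis of the electron-rich trisubstituted alkene with reductive NaBH4 work-up should cleave the isopropylidene end to the primary alcohol (future C10), the free secondary alcohol being inert to ozone at −78 °C.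

Step 3
Reactants: 4 (4R)-4-methylheptane-1,6-diol
Product: 5 (4R)-7-[(tert-butyldimethylsilyl)oxy]-4-methylheptan-2-ol
Conditions: TBSCl (1.05 equiv), imidazole, CH2Cl2, −10 → 0 °C
Reagents that add atoms: tert-butyldimethylsilyl chloride, CC(C)(C)[Si](C)(C)Cl
Why: Silylation with one equivalent of a bulky silyl chloride at low temperature is strongly selective for the primary over the secondary hydroxyl.

Step 4
Reactants: 5 (4R)-7-[(tert-butyldimethylsilyl)oxy]-4-methylheptan-2-ol
Product: 6 (4R)-7-[(tert-butyldimethylsilyl)oxy]-4-methylheptan-2-one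
Conditions: nPr4N[RuO4] (5 mol %), N-methylmorpholine N-oxide, 4 Å MS, CH2Cl2, rt
Reagents that add atoms: none
Why: Ley–Griffith oxidation converts the secondary alcohol to the methyl ketone under neutral conditions that spare the silyl ether, and the stereocentre β to the carbonyl is not epimerisable.

Step 5
Reactants: 6 (4R)-7-[(tert-butyldimethylsilyl)oxy]-4-methylheptan-2-one
Product: 7 tert-butyl{[(4R)-4,6-dimethylhept-6-en-1-yl]oxy}dimethylsilane
Conditions: Ph3PCH3Br, KOtBu, THF, 0 °C → rt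
Reagents that add atoms: methyltriphenylphosphonium bromide, [Br-].C[P+](c1ccccc1)(c1ccccc1)c1ccccc1 (the CH2 group)
Why: Wittig methylenation of an unhindered methyl ketone with Ph3P=CH2 gives the 1,1-disubstituted alkene whose carbons become C5 and C4.

Step 6
Reactants: 8 ethyl 2-methyl-3-oxobutanoate (ethyl 2-methylacetoacetate)
Product: 9 ethyl 2-diazopropanoate
Conditions: 4-acetamidobenzenesulfonyl azide, DBU, MeCN, 0 °C → rt
Reagents that add atoms: 4-acetamidobenzenesulfonyl azide, CC(=O)Nc1ccc(cc1)S(=O)(=O)N=[N+]=[N-]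
Why: Regitz deacylative diazo transfer: the enolate attacks the sulfonyl azide and the adduct fragments with transfer of the acetyl group to the sulfonamide, leaving the α-diazo ester.

Step 7
Reactants: 7 tert-butyl{[(4R)-4,6-dimethylhept-6-en-1-yl]oxy}dimethylsilane; 9 ethyl 2-diazopropanoate
Product: 10 ethyl 2-[(2R)-5-[(tert-butyldimethylsilyl)oxy]-2-methylpentyl]-1,2-dimethylcyclopropane-1-carboxylate (mixture of ring stereoisomers)
Conditions: Rh2(OAc)4 (2 mol %), CH2Cl2, rt, 9 (3 equiv) added by syringe pump over 12 h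
Reagents that add atoms: none
Why: Rhodium carbenoid cyclopropanation of the electron-rich 1,1-disubstituted alkene forms C3–C4 and C3–C5, slow addition of 9 limiting carbene dimerisation and 1,2-hydride shift; the two new ring centres form without control and all isomers are used.

Step 8
Reactants: 10 ethyl 2-[(2R)-5-[(tert-butyldimethylsilyl)oxy]-2-methylpentyl]-1,2-dimethylcyclopropane-1-carboxylate
Product: 11 {2-[(2R)-5-[(tert-butyldimethylsilyl)oxy]-2-methylpentyl]-1,2-dimethylcyclopropyl}methanol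
Conditions: i-Bu2AlH (2.5 equiv), CH2Cl2, −78 → 0 °C; aq KNaC4H4O6 work-up
Reagents that add atoms: none
Why: Hydride reduction of the ester with i-Bu2AlH gives the primary alcohol without touching the silyl ether or the cyclopropane.

Step 9
Reactants: 11 {2-[(2R)-5-[(tert-butyldimethylsilyl)oxy]-2-methylpentyl]-1,2-dimethylcyclopropyl}methanol
Product: 12 2-[(2R)-5-[(tert-butyldimethylsilyl)oxy]-2-methylpentyl]-1,2-dimethylcyclopropane-1-carbaldehyde
Conditions: nPr4N[RuO4] (5 mol %), N-methylmorpholine N-oxide, 4 Å MS, CH2Cl2, rt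
Reagents that add atoms: none
Why: Ley–Griffith oxidation under anhydrous conditions stops at the aldehyde, which has no α-hydrogen and therefore cannot enolise.

Step 10
Reactants: 12 2-[(2R)-5-[(tert-butyldimethylsilyl)oxy]-2-methylpentyl]-1,2-dimethylcyclopropane-1-carbaldehyde
Product: 13 tert-butyl{[(4R)-5-(2-ethenyl-1,2-dimethylcyclopropyl)-4-methylpentyl]oxy}dimethylsilane (mixture of ring stereoisomers)
Conditions: Ph3PCH3Br, KOtBu, THF, 0 °C → rt
Reagents that add atoms: methyltriphenylphosphonium bromide, [Br-].C[P+](c1ccccc1)(c1ccccc1)c1ccccc1 (the CH2 group)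
Why: Wittig methylenation with the unstabilised ylide works on α-quaternary, non-enolisable aldehydes and installs the vinyl group (future C2 and C1).

Step 11
Reactants: 13 tert-butyl{[(4R)-5-(2-ethenyl-1,2-dimethylcyclopropyl)-4-methylpentyl]oxy}dimethylsilane
Product: 14 tert-butyl{[(4R)-5-[(3R,5R)-5-ethenyl-3,5-dimethyl-1,2-dioxolan-3-yl]-4-methylpentyl]oxy}dimethylsilane (the isomer with chain and vinyl cis, after separation)
Conditions: PhSeSePh (0.2 equiv), AIBN (2,2'-azobis(2-methylpropionitrile), 0.1 equiv), O2 (1 atm, bubbled), MeCN, 0 °C, hν (sunlamp); chromatography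
Reagents that add atoms: dioxygen, O=O
Why: PhSe•, formed by photolysis of PhSeSePh, adds to the vinyl terminus, the cyclopropylcarbinyl radical opens by cleaving C3–C5 to the tertiary C5 radical and an allyl selenide, C5 captures O2 (O1–C5), and the peroxyl radical adds to C3 (O2–C3) with β-loss of PhSe•, which restores the vinyl group and carries the chain. This is the known selenyl- or thiyl-radical-mediated aerobic oxygenation of vinylcyclopropanes to 3-vinyl-1,2-dioxolanes. The dioxolane, the only ring formed, closes 5-exo-trig by attack of the peroxyl oxygen on the inner alkene carbon C3. C5 is set by the face on which the planar tertiary radical meets O2, for which the remote C7 centre offers no control, and C3 is set relative to C5 in the chair-like transition state of the closure, where the larger C6 chain on C5 prefers the pseudo-equatorial site and so ends cis to the new vinyl group. The step needs C3–C5 rather than C3–C4 cleavage, secured by the tertiary versus primary radical, and a single radical acceptor, secured by the absence of any other alkene in 13. It also needs the 3,5-cis relationship on the correct face: because methyl and CH2R differ little in size only a modest cis preference is expected, so the (3R,5R) isomer is to be separated by chromatography from its three diastereomers.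

Step 12
Reactants: 14 tert-butyl{[(4R)-5-[(3R,5R)-5-ethenyl-3,5-dimethyl-1,2-dioxolan-3-yl]-4-methylpentyl]oxy}dimethylsilane
Product: 15 (4R)-5-[(3R,5R)-5-ethenyl-3,5-dimethyl-1,2-dioxolan-3-yl]-4-methylpentan-1-ol
Conditions: HF·pyridine, pyridine/THF, 0 °C → rt
Reagents that add atoms: none
Why: Fluoride-mediated desilylation frees the C10 hydroxyl, and the peroxide, having no hydrogen on either oxygen-bearing carbon, cannot undergo Kornblum–DeLaMare fragmentation.

Step 13
Reactants: 15 (4R)-5-[(3R,5R)-5-ethenyl-3,5-dimethyl-1,2-dioxolan-3-yl]-4-methylpentan-1-ol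
Product: 16 (4R)-5-[(3R,5R)-5-ethenyl-3,5-dimethyl-1,2-dioxolan-3-yl]-4-methylpentanal
Conditions: Dess–Martin periodinane, pyridine, CH2Cl2, 0 °C → rt
Reagents that add atoms: none
Why: Dess–Martin oxidation takes the primary alcohol to the C10 aldehyde under buffered, non-reducing conditions that leave the O–O bond and the vinyl group untouched.

Step 14
Reactants: 17 1-phenylprop-2-en-1-ol (racemic)
Product: 19 ethyl (4E)-5-phenylpent-4-enoate, via ketene acetal 18 (not isolated)
Conditions: MeC(OEt)3 (excess), EtCO2H (cat.), 140 °C, EtOH distilled off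
Reagents that add atoms: triethyl orthoacetate, CC(OCC)(OCC)OCC
Why: Johnson–Claisen rearrangement through a chair transition state with phenyl equatorial gives the conjugated (E)-alkene (C14=C15) and destroys the carbinol centre, so the racemic alcohol suffices.

Step 15
Reactants: 19 ethyl (4E)-5-phenylpent-4-enoate
Product: 20 (4E)-5-phenylpent-4-en-1-ol
Conditions: LiAlH4, Et2O, 0 °C; aqueous work-up
Reagents that add atoms: none
Why: LiAlH4 reduction of the ester gives the primary alcohol, and the isolated styrenyl double bond is not reduced.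

Step 16
Reactants: 20 (4E)-5-phenylpent-4-en-1-ol
Product: 21 1-phenyl-5-{[(4E)-5-phenylpent-4-en-1-yl]sulfanyl}-1H-tetrazole
Conditions: 1-phenyl-1H-tetrazole-5-thiol, PPh3, DIAD, THF, 0 °C → rt
Reagents that add atoms: 1-phenyl-1H-tetrazole-5-thiol, Sc1nnnn1-c1ccccc1
Why: Mitsunobu thioetherification displaces the activated primary hydroxyl with the acidic heteroaryl thiol by SN2.

Step 17
Reactants: 21 1-phenyl-5-{[(4E)-5-phenylpent-4-en-1-yl]sulfanyl}-1H-tetrazole
Product: 22 1-phenyl-5-{[(4E)-5-phenylpent-4-en-1-yl]sulfonyl}-1H-tetrazole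
Conditions: 30% H2O2, (NH4)6Mo7O24·4H2O (10 mol %), EtOH, 0 °C → rt
Reagents that add atoms: hydrogen peroxide, OO
Why: Molybdate-catalysed sulfide-to-sulfone oxidation is much faster than epoxidation of the styrenyl alkene under these conditions.

Step 18
Reactants: 16 (4R)-5-[(3R,5R)-5-ethenyl-3,5-dimethyl-1,2-dioxolan-3-yl]-4-methylpentanal; 22 1-phenyl-5-{[(4E)-5-phenylpent-4-en-1-yl]sulfonyl}-1H-tetrazole
Product: 23 (3R,5R)-3-ethenyl-3,5-dimethyl-5-[(2R,5E,9E)-2-methyl-10-phenyldeca-5,9-dien-1-yl]-1,2-dioxolane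
Conditions: 22 (1.3 equiv), KN(SiMe3)2, DME, −60 °C, 30 min; then 16, −60 °C → rt
Reagents that add atoms: none
Why: Julia–Kocienski olefination: the metalated tetrazolyl sulfone adds to the aldehyde and Smiles rearrangement with loss of SO2 forms C10=C11, the potassium counter-ion in DME favouring the E isomer, while the hindered peroxide offers no acidic or electrophilic site at this temperature.

Step 19
Reactants: 23 (3R,5R)-3-ethenyl-3,5-dimethyl-5-[(2R,5E,9E)-2-methyl-10-phenyldeca-5,9-dien-1-yl]-1,2-dioxolane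
Product: 25 2-[(3S,5R)-3,5-dimethyl-5-[(2R,5E,9E)-2-methyl-10-phenyldeca-5,9-dien-1-yl]-1,2-dioxolan-3-yl]ethan-1-ol, via alkylborane 24 (not isolated)
Conditions: 9-BBN (1.3 equiv), THF, 0 °C → rt; then aq NaOH, 30% H2O2, 0 °C
Reagents that add atoms: hydrogen peroxide, OO (the hydroxyl oxygen); 9-borabicyclo[3.3.1]nonane, B1C2CCCC1CCC2 (in 24 only)
Why: Anti-Markovnikov hydroboration–oxidation with bulky 9-BBN should take the monosubstituted vinyl group far faster than the two (E)-1,2-disubstituted alkenes, and alkaline H2O2 does not attack a peroxide lacking α-hydrogens; the descriptor at C3 changes to S only because of CIP priorities.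

Step 20
Reactants: 25 2-[(3S,5R)-3,5-dimethyl-5-[(2R,5E,9E)-2-methyl-10-phenyldeca-5,9-dien-1-yl]-1,2-dioxolan-3-yl]ethan-1-ol
Product: 27 2-[(3R,5R)-3,5-dimethyl-5-[(2R,5E,9E)-2-methyl-10-phenyldeca-5,9-dien-1-yl]-1,2-dioxolan-3-yl]acetic acid, via aldehyde 26 (not isolated)
Conditions: TEMPO (2,2,6,6-tetramethylpiperidine-1-oxyl, 0.2 equiv), PhI(OAc)2 (2.5 equiv), MeCN/H2O 1:1, rt
Reagents that add atoms: water, O
Why: Oxoammonium (TEMPO/PhI(OAc)2) oxidation in aqueous acetonitrile takes the primary alcohol through the aldehyde hydrate to the acid without affecting alkenes, peroxide or any stereocentre.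

Compound list
1 | (R)-citronellal, (3R)-3,7-dimethyloct-6-enal | C[C@H](CCC=C(C)C)CC=O | starting material
2 | (4R)-4,8-dimethylnon-7-en-2-ol (C2 epimers) | C[C@H](CCC=C(C)C)CC(C)O | intermediate
3 | (4R)-6-(5,5-dimethyl-1,2,4-trioxolan-3-yl)-4-methylhexan-2-ol (ozonide, not isolated) | C[C@H](CCC1OOC(C)(C)O1)CC(C)O | intermediate
4 | (4R)-4-methylheptane-1,6-diol (C6 epimers) | C[C@H](CCCO)CC(C)O | intermediate
5 | (4R)-7-[(tert-butyldimethylsilyl)oxy]-4-methylheptan-2-ol | C[C@H](CCCO[Si](C)(C)C(C)(C)C)CC(C)O | intermediate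
6 | (4R)-7-[(tert-butyldimethylsilyl)oxy]-4-methylheptan-2-one | C[C@H](CCCO[Si](C)(C)C(C)(C)C)CC(C)=O | intermediate
7 | tert-butyl{[(4R)-4,6-dimethylhept-6-en-1-yl]oxy}dimethylsilane | C[C@H](CCCO[Si](C)(C)C(C)(C)C)CC(C)=C | intermediate
8 | ethyl 2-methyl-3-oxobutanoate | CCOC(=O)C(C)C(C)=O | starting material
9 | ethyl 2-diazopropanoate | CCOC(=O)C(C)=[N+]=[N-] | intermediate
10 | ethyl 2-[(2R)-5-[(tert-butyldimethylsilyl)oxy]-2-methylpentyl]-1,2-dimethylcyclopropane-1-carboxylate (ring stereoisomers) | C[C@H](CCCO[Si](C)(C)C(C)(C)C)CC1(C)CC1(C)C(=O)OCC | intermediate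
11 | {2-[(2R)-5-[(tert-butyldimethylsilyl)oxy]-2-methylpentyl]-1,2-dimethylcyclopropyl}methanol (ring stereoisomers) | C[C@H](CCCO[Si](C)(C)C(C)(C)C)CC1(C)CC1(C)CO | intermediate
12 | 2-[(2R)-5-[(tert-butyldimethylsilyl)oxy]-2-methylpentyl]-1,2-dimethylcyclopropane-1-carbaldehyde (ring stereoisomers) | C[C@H](CCCO[Si](C)(C)C(C)(C)C)CC1(C)CC1(C)C=O | intermediate
13 | tert-butyl{[(4R)-5-(2-ethenyl-1,2-dimethylcyclopropyl)-4-methylpentyl]oxy}dimethylsilane (ring stereoisomers) | C[C@H](CCCO[Si](C)(C)C(C)(C)C)CC1(C)CC1(C)C=C | intermediate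
14 | tert-butyl{[(4R)-5-[(3R,5R)-5-ethenyl-3,5-dimethyl-1,2-dioxolan-3-yl]-4-methylpentyl]oxy}dimethylsilane | C[C@H](CCCO[Si](C)(C)C(C)(C)C)C[C@]1(C)C[C@](C)(C=C)OO1 | intermediate
15 | (4R)-5-[(3R,5R)-5-ethenyl-3,5-dimethyl-1,2-dioxolan-3-yl]-4-methylpentan-1-ol | C[C@H](CCCO)C[C@]1(C)C[C@](C)(C=C)OO1 | intermediate
16 | (4R)-5-[(3R,5R)-5-ethenyl-3,5-dimethyl-1,2-dioxolan-3-yl]-4-methylpentanal | C[C@H](CCC=O)C[C@]1(C)C[C@](C)(C=C)OO1 | intermediate
17 | 1-phenylprop-2-en-1-ol (racemic) | C=CC(O)c1ccccc1 | starting material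
18 | [1-(1-ethoxyethenyloxy)prop-2-en-1-yl]benzene (ketene acetal, not isolated) | C=C(OCC)OC(C=C)c1ccccc1 | intermediate
19 | ethyl (4E)-5-phenylpent-4-enoate | CCOC(=O)CC/C=C/c1ccccc1 | intermediate
20 | (4E)-5-phenylpent-4-en-1-ol | OCCC/C=C/c1ccccc1 | intermediate
21 | 1-phenyl-5-{[(4E)-5-phenylpent-4-en-1-yl]sulfanyl}-1H-tetrazole | c1ccccc1/C=C/CCCSc1nnnn1-c1ccccc1 | intermediate
22 | 1-phenyl-5-{[(4E)-5-phenylpent-4-en-1-yl]sulfonyl}-1H-tetrazole | O=S(=O)(CCC/C=C/c1ccccc1)c1nnnn1-c1ccccc1 | intermediate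
23 | (3R,5R)-3-ethenyl-3,5-dimethyl-5-[(2R,5E,9E)-2-methyl-10-phenyldeca-5,9-dien-1-yl]-1,2-dioxolane | C[C@H](CC/C=C/CC/C=C/c1ccccc1)C[C@]1(C)C[C@](C)(C=C)OO1 | intermediate
24 | 9-{2-[(3S,5R)-3,5-dimethyl-5-[(2R,5E,9E)-2-methyl-10-phenyldeca-5,9-dien-1-yl]-1,2-dioxolan-3-yl]ethyl}-9-borabicyclo[3.3.1]nonane (not isolated) | C[C@H](CC/C=C/CC/C=C/c1ccccc1)C[C@]1(C)C[C@](C)(CCB2C3CCCC2CCC3)OO1 | intermediate
25 | 2-[(3S,5R)-3,5-dimethyl-5-[(2R,5E,9E)-2-methyl-10-phenyldeca-5,9-dien-1-yl]-1,2-dioxolan-3-yl]ethan-1-ol | C[C@H](CC/C=C/CC/C=C/c1ccccc1)C[C@]1(C)C[C@](C)(CCO)OO1 | intermediate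
26 | 2-[(3R,5R)-3,5-dimethyl-5-[(2R,5E,9E)-2-methyl-10-phenyldeca-5,9-dien-1-yl]-1,2-dioxolan-3-yl]acetaldehyde (not isolated) | C[C@H](CC/C=C/CC/C=C/c1ccccc1)C[C@]1(C)C[C@](C)(CC=O)OO1 | intermediate
27 | 2-[(3R,5R)-3,5-dimethyl-5-[(2R,5E,9E)-2-methyl-10-phenyldeca-5,9-dien-1-yl]-1,2-dioxolan-3-yl]acetic acid | C[C@H](CC/C=C/CC/C=C/c1ccccc1)C[C@]1(C)C[C@](C)(CC(=O)O)OO1 | target

Total step count: 20.
Longest linear sequence: 15 steps from (R)-citronellal (steps 1–5, 7–13, 18–20); step 6 and steps 14–17 are side branches.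

Steps most likely to fail

Step 11. The 5-exo closure may discriminate poorly between the methyl group and the CH2 chain on C5, and O2 may be captured on either face of the C5 radical, so the wanted isomer may be a minor share that is hard to separate. The chain may also stall if the tertiary peroxyl radical abstracts hydrogen faster than it cyclises. The fallback builds the same ring by a cationic [3+2] annulation and sets out from alkene 7. Ozonolysis in MeOH/CH2Cl2 at −78 °C should give the α-methoxy hydroperoxide tert-butyl{[(4R)-6-hydroperoxy-6-methoxy-4-methylheptyl]oxy}dimethylsilane F1. Silylation with Et3SiOTf and 2,6-lutidine gives the silylperoxy ketal tert-butyl{[(4R)-6-methoxy-4-methyl-6-[(triethylsilyl)peroxy]heptyl]oxy}dimethylsilane F2. SnCl4 in CH2Cl2 at −78 °C ionises F2 to the peroxycarbenium ion, which adds to the CH2 terminus of 4-bromo-2-methylbut-1-ene; the tertiary cation is closed by the peroxide oxygen with loss of the silyl group. After separation of diastereomers this gives tert-butyl{[(4R)-5-[(3R,5R)-5-(2-bromoethyl)-3,5-dimethyl-1,2-dioxolan-3-yl]-4-methylpentyl]oxy}dimethylsilane F3. Dehydrobromination with KOtBu in THF then comes back to the route at vinyl dioxolane 14. This avoids the radical chain but not the separation, which is moved to the more polar bromide.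

Step 7. The α-methyl carbenoid may collapse by 1,2-hydride shift to ethyl acrylate, or couple with a second molecule of 9, faster than it adds to the unactivated alkene. The fallback sets out from ketone 6 and delivers the ring CH2 (C4) instead of C3. Horner–Wadsworth–Emmons reaction with triethyl 2-phosphonopropanoate (NaH, DME, reflux) should give ethyl (5R)-8-[(tert-butyldimethylsilyl)oxy]-2,3,5-trimethyloct-2-enoate F4 as an E/Z mixture, which does not matter because the ring configuration is erased later. Reduction with i-Bu2AlH gives (5R)-8-[(tert-butyldimethylsilyl)oxy]-2,3,5-trimethyloct-2-en-1-ol F5. Hydroxyl-directed Simmons–Smith cyclopropanation (Et2Zn, CH2I2, CH2Cl2, 0 °C) of the tetrasubstituted allylic alcohol comes back to the route at cyclopropylmethanol 11.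

Step 19. The hindered, oxygen-flanked vinyl group may need conditions under which 9-BBN also adds to the C10=C11 or styrenyl alkene, or the borane may attack the O–O bond during the longer reaction time. The fallback hydroborates before the other alkenes exist and sets out from 14.
- 9-BBN in THF gives the adduct 9-{2-[(3S,5R)-5-[(2R)-5-[(tert-butyldimethylsilyl)oxy]-2-methylpentyl]-3,5-dimethyl-1,2-dioxolan-3-yl]ethyl}-9-borabicyclo[3.3.1]nonane F6, which NaOH/H2O2 oxidises without isolation to 2-[(3S,5R)-5-[(2R)-5-[(tert-butyldimethylsilyl)oxy]-2-methylpentyl]-3,5-dimethyl-1,2-dioxolan-3-yl]ethan-1-ol F7.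
- Ac2O/pyridine gives 2-[(3S,5R)-5-[(2R)-5-[(tert-butyldimethylsilyl)oxy]-2-methylpentyl]-3,5-dimethyl-1,2-dioxolan-3-yl]ethyl acetate F8.
- HF·pyridine frees the C10 hydroxyl to give 2-[(3S,5R)-5-[(2R)-5-hydroxy-2-methylpentyl]-3,5-dimethyl-1,2-dioxolan-3-yl]ethyl acetate F9.
- Dess–Martin oxidation gives 2-[(3S,5R)-3,5-dimethyl-5-[(2R)-2-methyl-5-oxopentyl]-1,2-dioxolan-3-yl]ethyl acetate F10.
- Julia–Kocienski olefination with sulfone 22 (KN(SiMe3)2, DME, −60 °C) gives 2-[(3S,5R)-3,5-dimethyl-5-[(2R,5E,9E)-2-methyl-10-phenyldeca-5,9-dien-1-yl]-1,2-dioxolan-3-yl]ethyl acetate F11.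
- Methanolysis with K2CO3 in MeOH comes back to the route at alcohol 25.

Further compounds
F1 | step 11 | tert-butyl{[(4R)-6-hydroperoxy-6-methoxy-4-methylheptyl]oxy}dimethylsilane | C[C@H](CCCO[Si](C)(C)C(C)(C)C)CC(C)(OC)OO
F2 | step 11 | tert-butyl{[(4R)-6-methoxy-4-methyl-6-[(triethylsilyl)peroxy]heptyl]oxy}dimethylsilane | C[C@H](CCCO[Si](C)(C)C(C)(C)C)CC(C)(OC)OO[Si](CC)(CC)CC
F3 | step 11 | tert-butyl{[(4R)-5-[(3R,5R)-5-(2-bromoethyl)-3,5-dimethyl-1,2-dioxolan-3-yl]-4-methylpentyl]oxy}dimethylsilane | C[C@H](CCCO[Si](C)(C)C(C)(C)C)C[C@]1(C)C[C@](C)(CCBr)OO1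
F4 | step 7 | ethyl (5R)-8-[(tert-butyldimethylsilyl)oxy]-2,3,5-trimethyloct-2-enoate (E/Z mixture) | C[C@H](CCCO[Si](C)(C)C(C)(C)C)CC(C)=C(C)C(=O)OCC
F5 | step 7 | (5R)-8-[(tert-butyldimethylsilyl)oxy]-2,3,5-trimethyloct-2-en-1-ol (E/Z mixture) | C[C@H](CCCO[Si](C)(C)C(C)(C)C)CC(C)=C(C)CO
F6 | step 19 | 9-{2-[(3S,5R)-5-[(2R)-5-[(tert-butyldimethylsilyl)oxy]-2-methylpentyl]-3,5-dimethyl-1,2-dioxolan-3-yl]ethyl}-9-borabicyclo[3.3.1]nonane | C[C@H](CCCO[Si](C)(C)C(C)(C)C)C[C@]1(C)C[C@](C)(CCB2C3CCCC2CCC3)OO1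
F7 | step 19 | 2-[(3S,5R)-5-[(2R)-5-[(tert-butyldimethylsilyl)oxy]-2-methylpentyl]-3,5-dimethyl-1,2-dioxolan-3-yl]ethan-1-ol | C[C@H](CCCO[Si](C)(C)C(C)(C)C)C[C@]1(C)C[C@](C)(CCO)OO1
F8 | step 19 | 2-[(3S,5R)-5-[(2R)-5-[(tert-butyldimethylsilyl)oxy]-2-methylpentyl]-3,5-dimethyl-1,2-dioxolan-3-yl]ethyl acetate | C[C@H](CCCO[Si](C)(C)C(C)(C)C)C[C@]1(C)C[C@](C)(CCOC(C)=O)OO1
F9 | step 19 | 2-[(3S,5R)-5-[(2R)-5-hydroxy-2-methylpentyl]-3,5-dimethyl-1,2-dioxolan-3-yl]ethyl acetate | C[C@H](CCCO)C[C@]1(C)C[C@](C)(CCOC(C)=O)OO1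
F10 | step 19 | 2-[(3S,5R)-3,5-dimethyl-5-[(2R)-2-methyl-5-oxopentyl]-1,2-dioxolan-3-yl]ethyl acetate | C[C@H](CCC=O)C[C@]1(C)C[C@](C)(CCOC(C)=O)OO1
F11 | step 19 | 2-[(3S,5R)-3,5-dimethyl-5-[(2R,5E,9E)-2-methyl-10-phenyldeca-5,9-dien-1-yl]-1,2-dioxolan-3-yl]ethyl acetate | C[C@H](CC/C=C/CC/C=C/c1ccccc1)C[C@]1(C)C[C@](C)(CCOC(C)=O)OO1
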